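**Retrosynthetic overview**
- The target is epiguibourtinidol-(4β→8)-epicatechin. The interflavan bond C4–C8 is made last, by biomimetic Friedel–Crafts capture of a 2,3-cis-flavan-4-yl cation by tetra-O-benzyl-(−)-epicatechin, followed by global hydrogenolysis.
- The 2,3-cis-3,4-trans electrophile comes from a 3-benzyloxy-2H-chromene by hydroboration–oxidation anti to the C2 aryl group; the chromene comes from a 3-benzyloxyflavanone by reduction and elimination.
- Ring C of the upper unit is made by a one-flask enantioselective aldol/SNAr annulation of 4-(benzyloxy)benzaldehyde with the silyl enol ether of an o-fluoroaryl benzyloxymethyl ketone: first C2–C3, then O1–C8a.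
- Enabling feature: C4 of ring C is bonded to ring A ortho to C8a (the carbon that holds O1) and is next to C3. Held as a ketone it makes C3 an enolate carbon and C8a–F an SNAr site, while O7 is meta to C8a and does not deactivate it; the same C4, para to O7 and ortho to O1, later ionises for the interflavan bond.
- Ring order: rings A and B and the whole lower flavan unit are bought; ring C of the upper unit is the only ring constructed.

Key step: step 3

Remark: compounds 1, 2, 6 and 14 are taken as commercial; a stereocentre that the route clears later (C3 in 7 to 10, C4 in 9 and 10) is left open in name and SMILES.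

**Step 1**
Reactants: 1 4-(benzyloxy)-1-bromo-2-fluorobenzene; 2 2-(benzyloxy)-N-methoxy-N-methylacetamide
Product: 4 2-(benzyloxy)-1-[4-(benzyloxy)-2-fluorophenyl]ethan-1-one, via aryllithium 3 (not isolated)
Conditions: n-BuLi, THF, −78 °C; then 2, −78 → −40 °C; 1 M HCl
Reagents that add atoms: none
Why: Br–Li exchange at −78 °C is faster than benzyne formation from the o-fluoroaryllithium, and the chelated tetrahedral adduct of the Weinreb amide prevents over-addition (Weinreb ketone synthesis).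

**Step 2**
Reactants: 4 2-(benzyloxy)-1-[4-(benzyloxy)-2-fluorophenyl]ethan-1-one
Product: 5 (Z)-{[2-(benzyloxy)-1-[4-(benzyloxy)-2-fluorophenyl]ethenyl]oxy}trimethylsilane
Conditions: TMSOTf, Et3N, CH2Cl2, 0 °C; filtered through basic alumina and used crude
Reagents that add atoms: trimethylsilyl trifluoromethanesulfonate, C[Si](C)(C)OS(=O)(=O)C(F)(F)F
Why: Soft enolisation and O-silylation of an aryl α-alkoxy ketone should give the (Z)-silyl enol ether; no stereocentre is formed.

**Step 3**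
Reactants: 5 (Z)-{[2-(benzyloxy)-1-[4-(benzyloxy)-2-fluorophenyl]ethenyl]oxy}trimethylsilane; 6 4-(benzyloxy)benzaldehyde
Product: 8 (2R)-3,7-bis(benzyloxy)-2-[4-(benzyloxy)phenyl]-2,3-dihydro-4H-chromen-4-one (C3 epimers), via trichlorosilyl aldolate 7 (not isolated)
Conditions: SiCl4 (1.5 equiv), (S,S)-bisphosphoramide (two N,N'-dimethyl-1,1'-binaphthyl-2,2'-diamine-derived cyclic phosphoramides linked by N,N'-dimethylpentane-1,5-diamine, 5 mol%), i-Pr2NEt (10 mol%), CH2Cl2, −78 °C; then CsF (12 equiv), DMF, −78 → 0 °C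
Reagents that add atoms: none
Why: The phosphoramide-bound trichlorosilyl cation activates aldehyde 6 and the enol silane attacks its Si face through an open transition state (Mukaiyama aldol; C2–C3 formed, silicon keeps the aldolate as 7); fluoride then strips the silicon and the C2 alkoxide adds to C8a, ipso to fluorine and ortho to the C4 carbonyl, and fluoride loss from the Meisenheimer adduct restores ring A (SNAr; O1–C8a formed). The closest known reaction types are the Lewis-base-catalysed, SiCl4-mediated enantioselective Mukaiyama aldol addition of ketone enol silanes to aromatic aldehydes and the alkoxide SNAr closure of o-fluoroaryl ketones to chroman-4-ones; together they amount to a stepwise oxa-[4+2] annulation of the Danishefsky type in which the C4a=C8a bond of ring A, with fluoride on C8a, plays the methoxyvinyl end of the diene. Ring C closes by 6-endo-trig attack of O1 on C8a of the aryl ketone unit C8a=C4a–C4=O, followed by elimination. C2 is set as R by the catalyst (the (S,S) antipode is chosen on the expectation of Si-face attack and would be exchanged for (R,R) if the first run shows the opposite sense); C3 is expected mainly anti but is not relied on, because it is cleared in step 5. The step needs O1 rather than O3 as the nucleophile and SNAr faster than retro-aldol cleavage: O3 is benzylated so no five-membered coumaranone can form, the C4 carbonyl activates C8a while O7 sits meta to it, and the fluoride stage is kept cold and short.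

**Step 4**
Reactants: 8 (2R)-3,7-bis(benzyloxy)-2-[4-(benzyloxy)phenyl]-2,3-dihydro-4H-chromen-4-one (C3 epimers)
Product: 9 (2R)-3,7-bis(benzyloxy)-2-[4-(benzyloxy)phenyl]-3,4-dihydro-2H-chromen-4-ol (C3 and C4 epimers)
Conditions: NaBH4, THF/MeOH, 0 °C
Reagents that add atoms: none
Why: Borohydride reduction of the aryl ketone leaves benzyl ethers and C2 untouched; the new C4 centre needs no control because it is cleared in step 5.

**Step 5**
Reactants: 9 (2R)-3,7-bis(benzyloxy)-2-[4-(benzyloxy)phenyl]-3,4-dihydro-2H-chromen-4-ol (C3 and C4 epimers)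
Product: 11 (2R)-3,7-bis(benzyloxy)-2-[4-(benzyloxy)phenyl]-2H-chromene, via C4 mesylate 10 (not isolated)
Conditions: MsCl, Et3N (excess), CH2Cl2, 0 → 23 °C; kept cold and dark, used directly
Reagents that add atoms: none
Why: The mesylate of this benzylic alcohol (C4 para to O7, ortho to O1) should ionise readily and Et3N removes H3 to give the conjugated enol ether (sulfonate-mediated dehydration, E1-type elimination); both epimeric centres converge and C2 is not involved.

**Step 6**
Reactants: 11 (2R)-3,7-bis(benzyloxy)-2-[4-(benzyloxy)phenyl]-2H-chromene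
Product: 13 (2R,3R,4S)-3,7-bis(benzyloxy)-2-[4-(benzyloxy)phenyl]-3,4-dihydro-2H-chromen-4-ol, via C4 alkylborane 12 (not isolated)
Conditions: BH3·THF, THF, 0 → 23 °C; then NaOH aq, H2O2, 0 °C
Reagents that add atoms: hydrogen peroxide, OO
Why: Hydroboration–oxidation of a cyclic enol ether puts boron on C4 (β to the enol oxygen and the less substituted carbon) and hydrogen on C3 in a syn addition anti to the C2 aryl group, so that 3-OBn ends cis to the aryl group and, after oxidation with retention, 4-OH ends trans to 3-OBn.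

**Step 7**
Reactants: 14 (−)-epicatechin, (2R,3R)-2-(3,4-dihydroxyphenyl)chromane-3,5,7-triol
Product: 15 (2R,3R)-5,7-bis(benzyloxy)-2-[3,4-bis(benzyloxy)phenyl]chroman-3-ol (5,7,3',4'-tetra-O-benzyl-(−)-epicatechin)
Conditions: BnBr (4.4 equiv), K2CO3, DMF, 0 → 23 °C
Reagents that add atoms: benzyl bromide, BrCc1ccccc1
Why: Williamson etherification under carbonate alkylates the four phenols and leaves the secondary 3-OH and both stereocentres untouched.

**Step 8**
Reactants: 13 (2R,3R,4S)-3,7-bis(benzyloxy)-2-[4-(benzyloxy)phenyl]-3,4-dihydro-2H-chromen-4-ol; 15 (2R,3R)-5,7-bis(benzyloxy)-2-[3,4-bis(benzyloxy)phenyl]chroman-3-ol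
Product: 16 (2R,3R,4R)-3,7-bis(benzyloxy)-2-[4-(benzyloxy)phenyl]-4-{(2R,3R)-5,7-bis(benzyloxy)-2-[3,4-bis(benzyloxy)phenyl]-3-hydroxychroman-8-yl}chromane
Conditions: 15 (4 equiv, excess recovered), TMSOTf (0.3 equiv), CH2Cl2, −78 → −30 °C; Et3N quench
Reagents that add atoms: none
Why: Acid ionises the 4-OH to the flavan-4-yl cation (stabilised by O7 para and O1 ortho) and C8 of the phloroglucinol-type ring of 15 should attack from the β-face, anti to the 3-OBn and C2 aryl groups that both lie on the α-face (biomimetic Friedel–Crafts alkylation as in proanthocyanidin synthesis), which sets C4 as R (4β, 3,4-trans).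

**Step 9**
Reactants: 16 (2R,3R,4R)-3,7-bis(benzyloxy)-2-[4-(benzyloxy)phenyl]-4-{(2R,3R)-5,7-bis(benzyloxy)-2-[3,4-bis(benzyloxy)phenyl]-3-hydroxychroman-8-yl}chromane
Product: 17 CNP0118995.2, (2R,3R,4R)-2-(4-hydroxyphenyl)-4-[(2R,3R)-2-(3,4-dihydroxyphenyl)-3,5,7-trihydroxychroman-8-yl]chromane-3,7-diol
Conditions: H2 (1 atm), Pd(OH)2/C, THF/MeOH/H2O, 23 °C; filtration, Sephadex LH-20
Reagents that add atoms: none
Why: Hydrogenolysis of the seven benzyl ethers under neutral conditions, as used for procyanidins, should leave the cyclic benzylic C2–O1 ethers, the interflavan bond and all five stereocentres intact.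

**Compound list**
1 | 4-(benzyloxy)-1-bromo-2-fluorobenzene | Fc1cc(OCc2ccccc2)ccc1Br | starting material
2 | 2-(benzyloxy)-N-methoxy-N-methylacetamide | CON(C)C(=O)COCc1ccccc1 | starting material
3 | [4-(benzyloxy)-2-fluorophenyl]lithium | [Li]c1ccc(OCc2ccccc2)cc1F | intermediate
4 | 2-(benzyloxy)-1-[4-(benzyloxy)-2-fluorophenyl]ethan-1-one | O=C(COCc1ccccc1)c1ccc(OCc2ccccc2)cc1F | intermediate
5 | (Z)-{[2-(benzyloxy)-1-[4-(benzyloxy)-2-fluorophenyl]ethenyl]oxy}trimethylsilane | C[Si](C)(C)O/C(=C\OCc1ccccc1)c1ccc(OCc2ccccc2)cc1F | intermediate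
6 | 4-(benzyloxy)benzaldehyde | O=Cc1ccc(OCc2ccccc2)cc1 | starting material
7 | (3R)-2-(benzyloxy)-1-[4-(benzyloxy)-2-fluorophenyl]-3-[4-(benzyloxy)phenyl]-3-[(trichlorosilyl)oxy]propan-1-one (C2 epimers) | O=C(c1ccc(OCc2ccccc2)cc1F)C(OCc1ccccc1)[C@H](O[Si](Cl)(Cl)Cl)c1ccc(OCc2ccccc2)cc1 | intermediate
8 | (2R)-3,7-bis(benzyloxy)-2-[4-(benzyloxy)phenyl]-2,3-dihydro-4H-chromen-4-one (C3 epimers) | C(c1ccccc1)Oc1ccc([C@H]2Oc3cc(OCc4ccccc4)ccc3C(=O)C2OCc2ccccc2)cc1 | intermediate
9 | (2R)-3,7-bis(benzyloxy)-2-[4-(benzyloxy)phenyl]-3,4-dihydro-2H-chromen-4-ol (C3 and C4 epimers) | C(c1ccccc1)Oc1ccc([C@H]2Oc3cc(OCc4ccccc4)ccc3C(O)C2OCc2ccccc2)cc1 | intermediate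
10 | (2R)-3,7-bis(benzyloxy)-2-[4-(benzyloxy)phenyl]-3,4-dihydro-2H-chromen-4-yl methanesulfonate (C3 and C4 epimers) | C(c1ccccc1)Oc1ccc([C@H]2Oc3cc(OCc4ccccc4)ccc3C(OS(C)(=O)=O)C2OCc2ccccc2)cc1 | intermediate
11 | (2R)-3,7-bis(benzyloxy)-2-[4-(benzyloxy)phenyl]-2H-chromene | C(c1ccccc1)Oc1ccc([C@H]2Oc3cc(OCc4ccccc4)ccc3C=C2OCc2ccccc2)cc1 | intermediate
12 | [(2R,3R,4S)-3,7-bis(benzyloxy)-2-[4-(benzyloxy)phenyl]-3,4-dihydro-2H-chromen-4-yl]borane | C(c1ccccc1)Oc1ccc([C@H]2Oc3cc(OCc4ccccc4)ccc3[C@H](B)[C@H]2OCc2ccccc2)cc1 | intermediate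
13 | (2R,3R,4S)-3,7-bis(benzyloxy)-2-[4-(benzyloxy)phenyl]-3,4-dihydro-2H-chromen-4-ol | C(c1ccccc1)Oc1ccc([C@H]2Oc3cc(OCc4ccccc4)ccc3[C@H](O)[C@H]2OCc2ccccc2)cc1 | intermediate
14 | (−)-epicatechin, (2R,3R)-2-(3,4-dihydroxyphenyl)chromane-3,5,7-triol | Oc1cc(O)c2c(c1)O[C@H](c1ccc(O)c(O)c1)[C@H](O)C2 | starting material
15 | (2R,3R)-5,7-bis(benzyloxy)-2-[3,4-bis(benzyloxy)phenyl]chroman-3-ol | c1ccccc1COc1cc(OCc3ccccc3)c2c(c1)O[C@H](c1ccc(OCc3ccccc3)c(OCc3ccccc3)c1)[C@H](O)C2 | intermediate
16 | (2R,3R,4R)-3,7-bis(benzyloxy)-2-[4-(benzyloxy)phenyl]-4-{(2R,3R)-5,7-bis(benzyloxy)-2-[3,4-bis(benzyloxy)phenyl]-3-hydroxychroman-8-yl}chromane | C(c1ccccc1)Oc1ccc([C@H]2Oc3cc(OCc4ccccc4)ccc3[C@H](c3c(OCc4ccccc4)cc(OCc4ccccc4)c4c3O[C@H](c3ccc(OCc5ccccc5)c(OCc5ccccc5)c3)[C@H](O)C4)[C@H]2OCc2ccccc2)cc1 | intermediate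
17 | CNP0118995.2, epiguibourtinidol-(4β→8)-epicatechin | Oc1ccc([C@H]2Oc3cc(O)ccc3[C@H](c3c(O)cc(O)c4c3O[C@H](c3ccc(O)c(O)c3)[C@H](O)C4)[C@H]2O)cc1 | target

**Step count and risks**
Total steps: 9. Longest linear sequence: 8 (steps 1 to 6, 8 and 9); step 7 is a one-step side branch.

Steps most likely to fail:

1. Step 3. In the fluoride stage the free aldolate may undergo retro-aldol cleavage, or the product may ring-open through its C3 enolate, faster than the SNAr closure; either process would erode the configuration at C2. Fallback: from 5 and 6 the same catalytic aldol addition is run but quenched cold with aqueous KF/KH2PO4, and the hydroxy ketone (3R)-2-(benzyloxy)-1-[4-(benzyloxy)-2-fluorophenyl]-3-[4-(benzyloxy)phenyl]-3-hydroxypropan-1-one F1 is isolated. NaBH4 reduction then gives (1R)-2-(benzyloxy)-3-[4-(benzyloxy)-2-fluorophenyl]-1-[4-(benzyloxy)phenyl]propane-1,3-diol F2, in which neither retro-aldol cleavage nor enolisation is possible. KOt-Bu in THF/DMPU at 60 °C should close ring C by intramolecular SNAr of the C1 alkoxide on the now unactivated aryl fluoride, and the route is rejoined at 9.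

2. Step 6. Borane may add with poor facial selectivity with respect to the C2 aryl group, may add partly with reversed regiochemistry, or the β-benzyloxy alkylborane may eliminate back to an alkene. Fallback: from 11, hydrolysis of the enol ether (1 M HCl, THF, 0 °C) gives (2R)-7-(benzyloxy)-2-[4-(benzyloxy)phenyl]chroman-3-one F3. LiBH(s-Bu)3 at −78 °C delivers hydride anti to the C2 aryl group to give the 2,3-cis alcohol (2R,3R)-7-(benzyloxy)-2-[4-(benzyloxy)phenyl]chroman-3-ol F4. DDQ with 2-ethoxyethanol in CH2Cl2 oxidises C4 to (2R,3R,4S)-7-(benzyloxy)-2-[4-(benzyloxy)phenyl]-4-(2-ethoxyethoxy)chroman-3-ol F5. TMSOTf-mediated coupling of F5 with excess 15 gives (2R,3R,4R)-7-(benzyloxy)-2-[4-(benzyloxy)phenyl]-4-{(2R,3R)-5,7-bis(benzyloxy)-2-[3,4-bis(benzyloxy)phenyl]-3-hydroxychroman-8-yl}chroman-3-ol F6, and hydrogenolysis over Pd(OH)2/C rejoins the route at 17.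

3. Step 8. The less stabilised 5-deoxy cation may form slowly at low temperature and then be captured at C6 instead of C8 of 15 or by ring A of a second molecule of 13, so that regioisomers and oligomers compete. Fallback: from 13, hydrogenolysis (H2, Pd(OH)2/C, EtOAc, short contact) gives the free flavan-3,4-diol (2R,3R,4S)-2-(4-hydroxyphenyl)chromane-3,4,7-triol F7. F7 is then condensed with an excess of unprotected 14 in 0.1 M aqueous HCl/EtOH at 23 °C (classical protecting-group-free biomimetic coupling), the 4→6 isomer is removed on Sephadex LH-20, and the route is rejoined at 17.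

**Further compounds**
F1 | step 3 | (3R)-2-(benzyloxy)-1-[4-(benzyloxy)-2-fluorophenyl]-3-[4-(benzyloxy)phenyl]-3-hydroxypropan-1-one (C2 epimers) | O=C(c1ccc(OCc2ccccc2)cc1F)C(OCc1ccccc1)[C@H](O)c1ccc(OCc2ccccc2)cc1
F2 | step 3 | (1R)-2-(benzyloxy)-3-[4-(benzyloxy)-2-fluorophenyl]-1-[4-(benzyloxy)phenyl]propane-1,3-diol (C2 and C3 epimers) | OC(c1ccc(OCc2ccccc2)cc1F)C(OCc1ccccc1)[C@H](O)c1ccc(OCc2ccccc2)cc1
F3 | step 6 | (2R)-7-(benzyloxy)-2-[4-(benzyloxy)phenyl]chroman-3-one | C(c1ccccc1)Oc1ccc([C@H]2Oc3cc(OCc4ccccc4)ccc3CC2=O)cc1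
F4 | step 6 | (2R,3R)-7-(benzyloxy)-2-[4-(benzyloxy)phenyl]chroman-3-ol | C(c1ccccc1)Oc1ccc([C@H]2Oc3cc(OCc4ccccc4)ccc3C[C@H]2O)cc1
F5 | step 6 | (2R,3R,4S)-7-(benzyloxy)-2-[4-(benzyloxy)phenyl]-4-(2-ethoxyethoxy)chroman-3-ol | C(c1ccccc1)Oc1ccc([C@H]2Oc3cc(OCc4ccccc4)ccc3[C@H](OCCOCC)[C@H]2O)cc1
F6 | step 6 | (2R,3R,4R)-7-(benzyloxy)-2-[4-(benzyloxy)phenyl]-4-{(2R,3R)-5,7-bis(benzyloxy)-2-[3,4-bis(benzyloxy)phenyl]-3-hydroxychroman-8-yl}chroman-3-ol | C(c1ccccc1)Oc1ccc([C@H]2Oc3cc(OCc4ccccc4)ccc3[C@H](c3c(OCc4ccccc4)cc(OCc4ccccc4)c4c3O[C@H](c3ccc(OCc5ccccc5)c(OCc5ccccc5)c3)[C@H](O)C4)[C@H]2O)cc1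
F7 | step 8 | (2R,3R,4S)-2-(4-hydroxyphenyl)chromane-3,4,7-triol | Oc1ccc([C@H]2Oc3cc(O)ccc3[C@H](O)[C@H]2O)cc1
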